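## Retrosynthetic overview

- The target is epicatechin-(4β→6)-epicatechin-(4β→8)-epicatechin-(4β→6)-epicatechin, and every ring C is cut at O1–C8a and C4a–C4.
- The strategy rests on this feature: in each unit the neighbouring ring A carbons C8a and C4a carry O1 and C4, and C4a lies beside the C5 oxygen, so the pair can be the triple bond of a 3-alkoxyaryne. O1, C2, C3 and C4 come from a threo trans-epoxy alcohol whose alkoxide adds to C8a and whose oxirane is opened at C4 by the aryl anion.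
- The aryl group on C4 of each new unit is ring A of the next unit. It carries one allyl-protected oxygen (the later triflate: para for a 4→6 link, ortho for 4→8) and a bromine beside it (the later trimethylsilyl group).
- Ring order: ring C of unit 1 (from 3,5-bis(benzyloxy)benzyne), then ring C of units 2, 3 and 4 (a terminal epoxide gives the C4 methylene). Each cycle is annulation, 3-O-benzylation, deallylation, silyl triflate formation.
- Hydrogenolysis of nineteen benzyl ethers ends the route.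

Key step: step 21

Remark: 3,5-bis(benzyloxy)phenol, 3,4-dihydroxyacetophenone and 3,4-bis(benzyloxy)benzaldehyde are taken as commercial.
Remark: the 2,3-cis flavan needs the threo (syn) epoxy alcohol, which simple hydrides disfavour, so the carbinol centre is set by a catalyst-controlled transfer hydrogenation.
Remark: the bromine on the pendant ring is added so that the silyl group can later be placed by bromine–lithium exchange without a late electrophilic halogenation.

## Route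

Step 1
Reactants: 1 3,5-bis(benzyloxy)phenol
Product: 2 3,5-bis(benzyloxy)phenyl N,N-diethylcarbamate
Conditions: Et2NCOCl, K2CO3, MeCN, reflux
Reagents that add atoms: N,N-diethylcarbamoyl chloride, CCN(CC)C(Cl)=O
Why: O-carbamoylation of the phenoxide (acyl substitution) installs the strong ortho-directing group needed for the next step.

Step 2
Reactants: 2 3,5-bis(benzyloxy)phenyl N,N-diethylcarbamate
Product: 4 2-bromo-3,5-bis(benzyloxy)phenyl N,N-diethylcarbamate, via aryllithium 3 (not isolated)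
Conditions: s-BuLi, TMEDA, THF, −78 °C; then BrCl2C–CCl2Br, −78 °C to rt
Reagents that add atoms: 1,2-dibromo-1,1,2,2-tetrachloroethane, BrC(Cl)(Cl)C(Cl)(Cl)Br
Why: Directed ortho-metalation, in which the carbamate and the neighbouring benzyloxy group jointly direct lithiation to C2, followed by bromine transfer from the perhaloethane to the aryllithium.

Step 3
Reactants: 4 2-bromo-3,5-bis(benzyloxy)phenyl N,N-diethylcarbamate
Product: 5 2-bromo-3,5-bis(benzyloxy)phenol
Conditions: NaOH, EtOH/H2O, reflux; then dilute HCl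
Reagents that add atoms: none
Why: Basic hydrolysis of the aryl carbamate frees the phenol while the benzyl ethers and the aryl bromide are inert.

Step 4
Reactants: 5 2-bromo-3,5-bis(benzyloxy)phenol
Product: 8 3,5-bis(benzyloxy)-2-(trimethylsilyl)phenyl trifluoromethanesulfonate, via silyl ether 6 (not isolated), via lithium phenoxide 7 (not isolated)
Conditions: HMDS, THF, 70 °C, then evaporation; n-BuLi, THF, −78 °C; Tf2O, −78 °C to rt
Reagents that add atoms: hexamethyldisilazane, C[Si](C)(C)N[Si](C)(C)C; trifluoromethanesulfonic anhydride, O=S(=O)(OS(=O)(=O)C(F)(F)F)C(F)(F)F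
Why: O-silylation, bromine–lithium exchange and 1,3 O→C silyl shift (retro-Brook rearrangement) give the ortho-silyl phenoxide, which is triflated in the same flask, the standard entry to ortho-silylaryl triflates.

Step 5
Reactants: 1 3,5-bis(benzyloxy)phenol
Product: 9 2,6-bis(benzyloxy)-4-hydroxybenzaldehyde
Conditions: POCl3, DMF, MeCN, 0 °C to rt; then aq NaOH, then acidification
Reagents that add atoms: N,N-dimethylformamide, CN(C)C=O; water, O
Why: Vilsmeier–Haack formylation of a 3,5-dialkoxyphenol should go mainly para to the free hydroxyl, and the minor chelated ortho isomer is removed by chromatography.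

Step 6
Reactants: 9 2,6-bis(benzyloxy)-4-hydroxybenzaldehyde
Product: 10 2,6-bis(benzyloxy)-3-bromo-4-hydroxybenzaldehyde
Conditions: NBS (1.0 equiv), MeCN, −20 to 0 °C
Reagents that add atoms: N-bromosuccinimide, O=C1CCC(=O)N1Br
Why: Electrophilic aromatic bromination ortho to the free phenol, where the two open positions are equivalent so only one monobromide can form.

Step 7
Reactants: 10 2,6-bis(benzyloxy)-3-bromo-4-hydroxybenzaldehyde
Product: 11 4-(allyloxy)-2,6-bis(benzyloxy)-3-bromobenzaldehyde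
Conditions: allyl bromide, K2CO3, DMF, rt
Reagents that add atoms: allyl bromide, C=CCBr
Why: Williamson etherification of the acidic phenol gives the allyl ether that is later removed in the presence of benzyl ethers.

Step 8
Reactants: 5 2-bromo-3,5-bis(benzyloxy)phenol
Product: 12 4,6-bis(benzyloxy)-3-bromo-2-hydroxybenzaldehyde
Conditions: MgCl2, Et3N, paraformaldehyde, MeCN, reflux
Reagents that add atoms: formaldehyde (as paraformaldehyde), C=O
Why: Casnati–Skattebøl ortho-formylation through the magnesium phenoxide can only go to C6, the one free position ortho to the hydroxyl.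

Step 9
Reactants: 12 4,6-bis(benzyloxy)-3-bromo-2-hydroxybenzaldehyde
Product: 13 2-(allyloxy)-4,6-bis(benzyloxy)-3-bromobenzaldehyde
Conditions: allyl bromide, Cs2CO3, DMF, 50 °C
Reagents that add atoms: allyl bromide, C=CCBr
Why: Williamson etherification, with the caesium phenoxide overcoming the hydrogen bond to the aldehyde and the flanking bromine.

Step 10
Reactants: 14 3,4-dihydroxyacetophenone
Product: 15 1-[3,4-bis(benzyloxy)phenyl]ethan-1-one
Conditions: BnBr, K2CO3, DMF, 60 °C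
Reagents that add atoms: benzyl bromide, BrCc1ccccc1
Why: Double Williamson benzylation of the catechol.

Step 11
Reactants: 15 1-[3,4-bis(benzyloxy)phenyl]ethan-1-one; 11 4-(allyloxy)-2,6-bis(benzyloxy)-3-bromobenzaldehyde
Product: 16 (E)-3-[4-(allyloxy)-2,6-bis(benzyloxy)-3-bromophenyl]-1-[3,4-bis(benzyloxy)phenyl]prop-2-en-1-one
Conditions: KOH, EtOH/THF, rt
Reagents that add atoms: none
Why: Claisen–Schmidt condensation of the methyl ketone with the non-enolisable aldehyde gives the E-enone after dehydration.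

Step 12
Reactants: 16 the E-chalcone from step 11
Product: 17 [(2R,3S)-3-[4-(allyloxy)-2,6-bis(benzyloxy)-3-bromophenyl]oxiran-2-yl][3,4-bis(benzyloxy)phenyl]methanone
Conditions: La(OiPr)3 (10 mol%), (S)-BINOL (10 mol%), Ph3As=O (10 mol%), TBHP (decane), 4 Å MS, THF, rt
Reagents that add atoms: tert-butyl hydroperoxide, CC(C)(C)OO
Why: Lanthanum–BINOL-catalysed nucleophilic epoxidation of the enone gives the trans-oxirane from the E-alkene, and the ligand sets both oxirane centres by choosing the enone face ((S)-BINOL is expected to give 2R,3S by analogy with chalcone, otherwise its antipode is used).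

Step 13
Reactants: 17 the (2R,3S)-epoxy ketone from step 12
Product: 18 (R)-[3,4-bis(benzyloxy)phenyl]{(2S,3S)-3-[4-(allyloxy)-2,6-bis(benzyloxy)-3-bromophenyl]oxiran-2-yl}methanol
Conditions: RuCl(p-cymene)[(S,S)-TsDPEN] (2 mol%), HCO2Na, THF/H2O, 35 °C; Et3N-washed silica
Reagents that add atoms: none
Why: Noyori–Ikariya asymmetric transfer hydrogenation, in which the (S,S) catalyst delivers hydride to the aryl ketone in the sense that gives (S)-1-phenylethanol from acetophenone, sets the (R)-carbinol and so the threo epoxy alcohol against the erythro preference of simple hydrides, while the neutral formate medium spares the acid-labile oxirane.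

Step 14
Reactants: 15 1-[3,4-bis(benzyloxy)phenyl]ethan-1-one; 13 2-(allyloxy)-4,6-bis(benzyloxy)-3-bromobenzaldehyde
Product: 19 (E)-3-[2-(allyloxy)-4,6-bis(benzyloxy)-3-bromophenyl]-1-[3,4-bis(benzyloxy)phenyl]prop-2-en-1-one
Conditions: KOH, EtOH/THF, rt
Reagents that add atoms: none
Why: Claisen–Schmidt condensation as in step 11.

Step 15
Reactants: 19 the E-chalcone from step 14
Product: 20 [(2R,3S)-3-[2-(allyloxy)-4,6-bis(benzyloxy)-3-bromophenyl]oxiran-2-yl][3,4-bis(benzyloxy)phenyl]methanone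
Conditions: La(OiPr)3 (10 mol%), (S)-BINOL (10 mol%), Ph3As=O (10 mol%), TBHP (decane), 4 Å MS, THF, rt
Reagents that add atoms: tert-butyl hydroperoxide, CC(C)(C)OO
Why: The same ligand-controlled nucleophilic epoxidation as in step 12 sets the trans-(2R,3S)-oxirane.

Step 16
Reactants: 20 the (2R,3S)-epoxy ketone from step 15
Product: 21 (R)-[3,4-bis(benzyloxy)phenyl]{(2S,3S)-3-[2-(allyloxy)-4,6-bis(benzyloxy)-3-bromophenyl]oxiran-2-yl}methanol
Conditions: RuCl(p-cymene)[(S,S)-TsDPEN] (2 mol%), HCO2Na, THF/H2O, 35 °C; Et3N-washed silica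
Reagents that add atoms: none
Why: Catalyst-controlled asymmetric transfer hydrogenation as in step 13 sets the (R)-carbinol of the threo epoxy alcohol.

Step 17
Reactants: 22 3,4-bis(benzyloxy)benzaldehyde
Product: 23 racemic 1-[3,4-bis(benzyloxy)phenyl]prop-2-en-1-ol
Conditions: vinylmagnesium bromide, THF, 0 °C; aq NH4Cl
Reagents that add atoms: vinylmagnesium bromide, C=C[Mg]Br
Why: Grignard addition to the aldehyde gives the secondary allylic alcohol for kinetic resolution.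

Step 18
Reactants: 23 racemic 1-[3,4-bis(benzyloxy)phenyl]prop-2-en-1-ol
Product: 24 (S)-[3,4-bis(benzyloxy)phenyl][(2R)-oxiran-2-yl]methanol (erythro)
Conditions: Ti(OiPr)4 (0.2 equiv), L-(+)-diisopropyl tartrate (0.25 equiv), TBHP (0.45 equiv), 4 Å MS, CH2Cl2, −20 °C
Reagents that add atoms: tert-butyl hydroperoxide, CC(C)(C)OO
Why: Sharpless kinetic resolution, in which the L-(+)-tartrate complex should epoxidise the (R)-enantiomer of 23 fast and erythro-selectively and so set the (2R)-oxirane centre, leaving the (S)-allylic alcohol behind.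

Step 19
Reactants: 24 the erythro epoxy alcohol from step 18
Product: 25 [3,4-bis(benzyloxy)phenyl][(2R)-oxiran-2-yl]methanone
Conditions: Dess–Martin periodinane, CH2Cl2, 0 °C to rt
Reagents that add atoms: none
Why: Dess–Martin oxidation removes the wrongly configured carbinol centre while the oxirane centre, which does not enolise readily, is kept.

Step 20
Reactants: 25 the (2R)-epoxy ketone from step 19
Product: 26 (R)-[3,4-bis(benzyloxy)phenyl][(2R)-oxiran-2-yl]methanol (threo)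
Conditions: RuCl(p-cymene)[(S,S)-TsDPEN] (2 mol%), HCO2Na, THF/H2O, 35 °C
Reagents that add atoms: none
Why: Catalyst-controlled asymmetric transfer hydrogenation as in step 13 sets the (R)-carbinol, and the erythro isomer arising from any minor oxirane enantiomer is a separable diastereomer.

Step 21
Reactants: 18 the threo epoxy alcohol from step 13; 8 3,5-bis(benzyloxy)-2-(trimethylsilyl)phenyl trifluoromethanesulfonate
Product: 29 (2R,3R)-4β-[4-(allyloxy)-2,6-bis(benzyloxy)-3-bromophenyl]-5,7-bis(benzyloxy)-2-[3,4-bis(benzyloxy)phenyl]chroman-3-ol (2,3-cis and 3,4-trans), via potassium alkoxide 27 (not isolated), via aryne 28 (not isolated)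
Conditions: alcohol 18, KH (1.05 equiv), 18-crown-6, THF, 0 °C; then 8 (1.2 equiv), CsF (3 equiv), 0 °C to rt; aq NH4Cl
Reagents that add atoms: none
Why: Proposed new method: fluoride removes the silyl group of 8 and triflate leaves, giving aryne 28, whose triple bond is distorted by the inductively withdrawing benzyloxy group beside it, so that alkoxide 27 adds to the remote carbon (future C8a) and the aryl anion appears ortho to that ether oxygen (future C4a). The anion then opens the tethered oxirane at the benzylic carbon in a 6-endo SN2 step, which closes ring C by forming O1–C8a and then C4a–C4. The closest known chemistry is the three-component coupling of arynes, in which an oxygen nucleophile adds and the aryl anion is trapped by a carbon electrophile, joined to the Parham-type cyclisation of ortho-lithiated aryl glycidyl ethers to chroman-3-ols. C4 is set by inversion at the (3S)-oxirane carbon, which puts the C4 aryl group trans to the C3 oxygen, while C2 and C3 are carried over unchanged from 18 and give the 2,3-cis relation. The step needs O-addition at C8a and not at the carbon beside the ether, which the aryne distortion secures, and opening at C4 and not 5-exo at C3, which the electron-rich benzylic position and the strain of a benzo-fused five-membered transition state secure. The proton-free medium (KH, THF) keeps the aryl anion from being quenched before it cyclises.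

Step 22
Reactants: 29 the unit 1 flavan-3-ol from step 21
Product: 30 3-O-benzyl ether of 29
Conditions: NaH, BnBr, Bu4NI (cat.), DMF, 0 °C to rt
Reagents that add atoms: benzyl bromide, BrCc1ccccc1
Why: Williamson benzylation masks the secondary alcohol, which would otherwise be triflated later and would quench the aryl anion of the next annulation.

Step 23
Reactants: 30 3-O-benzyl ether of 29
Product: 31 phenol from 30 (pendant ring now 2,6-bis(benzyloxy)-3-bromo-4-hydroxyphenyl)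
Conditions: Pd(PPh3)4 (5 mol%), morpholine, THF, rt
Reagents that add atoms: none
Why: Tsuji–Trost deallylation with zerovalent palladium transfers the allyl group to morpholine at room temperature, where the hindered electron-rich aryl bromide and the benzyl ethers do not react.

Step 24
Reactants: 31 the phenol from step 23
Product: 34 unit 1 silyl triflate (pendant ring now 2,6-bis(benzyloxy)-3-(trimethylsilyl)-4-(triflyloxy)phenyl), via silyl ether 32 (not isolated), via lithium phenoxide 33 (not isolated)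
Conditions: HMDS, THF, 70 °C, then evaporation; n-BuLi, THF, −78 °C; Tf2O, −78 °C to rt
Reagents that add atoms: hexamethyldisilazane, C[Si](C)(C)N[Si](C)(C)C; trifluoromethanesulfonic anhydride, O=S(=O)(OS(=O)(=O)C(F)(F)F)C(F)(F)F
Why: The retro-Brook sequence of step 4 applies because bromine–lithium exchange at −78 °C is faster than deprotonation of any benzylic position, and the silyl group moves from oxygen to the carbon that will become C4a of unit 2.

Step 25
Reactants: 34 the unit 1 silyl triflate from step 24; 21 the threo epoxy alcohol from step 16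
Product: 37 dimer 3-ol (perbenzylated unit 1 linked 4β→6 to unit 2 that has a free 3-OH and a 4β-[2-(allyloxy)-4,6-bis(benzyloxy)-3-bromophenyl] group), via potassium alkoxide 35 (not isolated), via aryne 36 (not isolated)
Conditions: alcohol 21 (1.5 equiv), KH, 18-crown-6, THF, 0 °C; then 34 (1.0 equiv), CsF, 0 °C to rt; aq NH4Cl
Reagents that add atoms: none
Why: Proposed new method: the alkoxide–aryne addition and 6-endo epoxide opening of step 21 (closest known: three-component aryne couplings and the Parham cyclisation of aryl glycidyl ethers) are run on aryne 36, where the benzyloxy group beside the triple bond again sends the alkoxide oxygen to the remote carbon (C8a of unit 2), so that ring C of unit 2 closes on C4a with the 4→6 link already in place, C4 set by inversion and C2 and C3 taken from 21.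

Step 26
Reactants: 37 the dimer 3-ol from step 25
Product: 38 3-O-benzyl ether of 37
Conditions: NaH, BnBr, Bu4NI (cat.), DMF, 0 °C to rt
Reagents that add atoms: benzyl bromide, BrCc1ccccc1
Why: Williamson benzylation as in step 22.

Step 27
Reactants: 38 3-O-benzyl ether of 37
Product: 39 phenol from 38 (pendant ring now 4,6-bis(benzyloxy)-3-bromo-2-hydroxyphenyl)
Conditions: Pd(PPh3)4 (5 mol%), morpholine, THF, rt
Reagents that add atoms: none
Why: Tsuji–Trost deallylation as in step 23.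

Step 28
Reactants: 39 the phenol from step 27
Product: 42 dimer silyl triflate (pendant ring now 4,6-bis(benzyloxy)-3-(trimethylsilyl)-2-(triflyloxy)phenyl), via silyl ether 40 (not isolated), via lithium phenoxide 41 (not isolated)
Conditions: HMDS, THF, 70 °C, then evaporation; n-BuLi, THF, −78 °C; Tf2O, −78 °C to rt
Reagents that add atoms: hexamethyldisilazane, C[Si](C)(C)N[Si](C)(C)C; trifluoromethanesulfonic anhydride, O=S(=O)(OS(=O)(=O)C(F)(F)F)C(F)(F)F
Why: Retro-Brook sequence as in step 24, which here places silicon on the future C4a and triflate on the future C8a of unit 3.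

Step 29
Reactants: 42 the dimer silyl triflate from step 28; 18 the threo epoxy alcohol from step 13
Product: 45 trimer 3-ol (perbenzylated units 1 and 2 then unit 3 linked 4β→8 with a free 3-OH and a 4β-[4-(allyloxy)-2,6-bis(benzyloxy)-3-bromophenyl] group), via sodium alkoxide 43 (not isolated), via aryne 44 (not isolated)
Conditions: alcohol 18 (1.5 equiv), NaH, 15-crown-5, THF, 0 °C to rt; then 42 (1.0 equiv), CsF, 0 °C to rt; aq NH4Cl
Reagents that add atoms: none
Why: Proposed new method: the annulation of step 21 (closest known: three-component aryne couplings and the Parham cyclisation of aryl glycidyl ethers) is run on aryne 44 with the sodium alkoxide 43, chosen for this crowded case because the smaller sodium ion, still proton-free and freed by 15-crown-5, is the stronger Lewis acid and should hold the oxirane oxygen during ring closure; the distortion by the benzyloxy group on the future C5 must direct the alkoxide oxygen to the aryne carbon beside the C4 substituent of unit 2 (future C8a of unit 3), after which the anion on C4a opens the oxirane 6-endo with inversion at C4, giving the 4→8 link with C2 and C3 taken from 18.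

Step 30
Reactants: 45 the trimer 3-ol from step 29
Product: 46 3-O-benzyl ether of 45
Conditions: NaH, BnBr, Bu4NI (cat.), DMF, 0 °C to rt
Reagents that add atoms: benzyl bromide, BrCc1ccccc1
Why: Williamson benzylation as in step 22.

Step 31
Reactants: 46 3-O-benzyl ether of 45
Product: 47 phenol from 46 (pendant ring now 2,6-bis(benzyloxy)-3-bromo-4-hydroxyphenyl)
Conditions: Pd(PPh3)4 (5 mol%), morpholine, THF, rt
Reagents that add atoms: none
Why: Tsuji–Trost deallylation as in step 23.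

Step 32
Reactants: 47 the phenol from step 31
Product: 50 trimer silyl triflate (pendant ring now 2,6-bis(benzyloxy)-3-(trimethylsilyl)-4-(triflyloxy)phenyl), via silyl ether 48 (not isolated), via lithium phenoxide 49 (not isolated)
Conditions: HMDS, THF, 70 °C, then evaporation; n-BuLi, THF, −78 °C; Tf2O, −78 °C to rt
Reagents that add atoms: hexamethyldisilazane, C[Si](C)(C)N[Si](C)(C)C; trifluoromethanesulfonic anhydride, O=S(=O)(OS(=O)(=O)C(F)(F)F)C(F)(F)F
Why: Retro-Brook sequence as in step 24.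

Step 33
Reactants: 50 the trimer silyl triflate from step 32; 26 the threo terminal epoxy alcohol from step 20
Product: 53 protected tetramer (nineteen benzyl ethers and a free 3-OH on unit 4), via potassium alkoxide 51 (not isolated), via aryne 52 (not isolated)
Conditions: alcohol 26 (1.5 equiv), KH, 18-crown-6, THF, 0 °C; then 50 (1.0 equiv), CsF, 0 °C to rt; aq NH4Cl
Reagents that add atoms: none
Why: Proposed new method: the annulation of step 21 is run with the terminal epoxy alkoxide 51 on aryne 52, where oxygen again adds to the remote carbon (C8a of unit 4) and the aryl anion opens the oxirane at its unhindered CH2 in the 6-endo mode, a closure related to the Parham-type cyclisation of ortho-metalated aryl glycidyl ethers to chroman-3-ols, so that no new stereocentre forms and C2 and C3 of unit 4 come from 26.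

Step 34
Reactants: 53 the protected tetramer from step 33
Product: 54 CNP0120618.1, epicatechin-(4β→6)-epicatechin-(4β→8)-epicatechin-(4β→6)-epicatechin
Conditions: H2 (1 atm), Pd(OH)2/C, THF/MeOH/H2O, rt
Reagents that add atoms: none
Why: Hydrogenolysis of all nineteen benzyl ethers under mild neutral conditions, which are standard for benzylated procyanidins and should leave the interflavan bonds and the C2–O1 bonds intact.

## Compound list

1 | 3,5-bis(benzyloxy)phenol | Oc1cc(OCc2ccccc2)cc(OCc2ccccc2)c1 | starting material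
2 | 3,5-bis(benzyloxy)phenyl N,N-diethylcarbamate | CCN(CC)C(=O)Oc1cc(OCc2ccccc2)cc(OCc2ccccc2)c1 | intermediate
3 | 2-lithio-3,5-bis(benzyloxy)phenyl N,N-diethylcarbamate | CCN(CC)C(=O)Oc1cc(OCc2ccccc2)cc(OCc2ccccc2)c1[Li] | intermediate
4 | 2-bromo-3,5-bis(benzyloxy)phenyl N,N-diethylcarbamate | CCN(CC)C(=O)Oc1cc(OCc2ccccc2)cc(OCc2ccccc2)c1Br | intermediate
5 | 2-bromo-3,5-bis(benzyloxy)phenol | Oc1cc(OCc2ccccc2)cc(OCc2ccccc2)c1Br | intermediate
6 | [2-bromo-3,5-bis(benzyloxy)phenoxy]trimethylsilane | C[Si](C)(C)Oc1cc(OCc2ccccc2)cc(OCc2ccccc2)c1Br | intermediate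
7 | lithium 3,5-bis(benzyloxy)-2-(trimethylsilyl)phenoxide | [Li+].[O-]c1cc(OCc2ccccc2)cc(OCc2ccccc2)c1[Si](C)(C)C | intermediate
8 | 3,5-bis(benzyloxy)-2-(trimethylsilyl)phenyl trifluoromethanesulfonate | C[Si](C)(C)c1c(OCc2ccccc2)cc(OCc2ccccc2)cc1OS(=O)(=O)C(F)(F)F | intermediate
9 | 2,6-bis(benzyloxy)-4-hydroxybenzaldehyde | O=Cc1c(OCc2ccccc2)cc(O)cc1OCc1ccccc1 | intermediate
10 | 2,6-bis(benzyloxy)-3-bromo-4-hydroxybenzaldehyde | O=Cc1c(OCc2ccccc2)c(Br)c(O)cc1OCc1ccccc1 | intermediate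
11 | 4-(allyloxy)-2,6-bis(benzyloxy)-3-bromobenzaldehyde | O=Cc1c(OCc2ccccc2)c(Br)c(OCC=C)cc1OCc1ccccc1 | intermediate
12 | 4,6-bis(benzyloxy)-3-bromo-2-hydroxybenzaldehyde | O=Cc1c(O)c(Br)c(OCc2ccccc2)cc1OCc1ccccc1 | intermediate
13 | 2-(allyloxy)-4,6-bis(benzyloxy)-3-bromobenzaldehyde | O=Cc1c(OCC=C)c(Br)c(OCc2ccccc2)cc1OCc1ccccc1 | intermediate
14 | 3,4-dihydroxyacetophenone | CC(=O)c1ccc(O)c(O)c1 | starting material
15 | 1-[3,4-bis(benzyloxy)phenyl]ethan-1-one | CC(=O)c1ccc(OCc2ccccc2)c(OCc2ccccc2)c1 | intermediate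
16 | (E)-3-[4-(allyloxy)-2,6-bis(benzyloxy)-3-bromophenyl]-1-[3,4-bis(benzyloxy)phenyl]prop-2-en-1-one | O=C(/C=C/c1c(OCc2ccccc2)c(Br)c(OCC=C)cc1OCc1ccccc1)c1ccc(OCc2ccccc2)c(OCc2ccccc2)c1 | intermediate
17 | [(2R,3S)-3-[4-(allyloxy)-2,6-bis(benzyloxy)-3-bromophenyl]oxiran-2-yl][3,4-bis(benzyloxy)phenyl]methanone | O=C(c1ccc(OCc2ccccc2)c(OCc2ccccc2)c1)[C@@H]1O[C@H]1c1c(OCc2ccccc2)c(Br)c(OCC=C)cc1OCc1ccccc1 | intermediate
18 | (R)-[3,4-bis(benzyloxy)phenyl]{(2S,3S)-3-[4-(allyloxy)-2,6-bis(benzyloxy)-3-bromophenyl]oxiran-2-yl}methanol (threo, trans-oxirane) | O[C@H](c1ccc(OCc2ccccc2)c(OCc2ccccc2)c1)[C@@H]1O[C@H]1c1c(OCc2ccccc2)c(Br)c(OCC=C)cc1OCc1ccccc1 | intermediate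
19 | (E)-3-[2-(allyloxy)-4,6-bis(benzyloxy)-3-bromophenyl]-1-[3,4-bis(benzyloxy)phenyl]prop-2-en-1-one | O=C(/C=C/c1c(OCC=C)c(Br)c(OCc2ccccc2)cc1OCc1ccccc1)c1ccc(OCc2ccccc2)c(OCc2ccccc2)c1 | intermediate
20 | [(2R,3S)-3-[2-(allyloxy)-4,6-bis(benzyloxy)-3-bromophenyl]oxiran-2-yl][3,4-bis(benzyloxy)phenyl]methanone | O=C(c1ccc(OCc2ccccc2)c(OCc2ccccc2)c1)[C@@H]1O[C@H]1c1c(OCC=C)c(Br)c(OCc2ccccc2)cc1OCc1ccccc1 | intermediate
21 | (R)-[3,4-bis(benzyloxy)phenyl]{(2S,3S)-3-[2-(allyloxy)-4,6-bis(benzyloxy)-3-bromophenyl]oxiran-2-yl}methanol (threo, trans-oxirane) | O[C@H](c1ccc(OCc2ccccc2)c(OCc2ccccc2)c1)[C@@H]1O[C@H]1c1c(OCC=C)c(Br)c(OCc2ccccc2)cc1OCc1ccccc1 | intermediate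
22 | 3,4-bis(benzyloxy)benzaldehyde | O=Cc1ccc(OCc2ccccc2)c(OCc2ccccc2)c1 | starting material
23 | racemic 1-[3,4-bis(benzyloxy)phenyl]prop-2-en-1-ol | OC(C=C)c1ccc(OCc2ccccc2)c(OCc2ccccc2)c1 | intermediate
24 | (S)-[3,4-bis(benzyloxy)phenyl][(2R)-oxiran-2-yl]methanol (erythro) | O[C@@H](c1ccc(OCc2ccccc2)c(OCc2ccccc2)c1)[C@@H]1OC1 | intermediate
25 | [3,4-bis(benzyloxy)phenyl][(2R)-oxiran-2-yl]methanone | O=C(c1ccc(OCc2ccccc2)c(OCc2ccccc2)c1)[C@@H]1OC1 | intermediate
26 | (R)-[3,4-bis(benzyloxy)phenyl][(2R)-oxiran-2-yl]methanol (threo) | O[C@H](c1ccc(OCc2ccccc2)c(OCc2ccccc2)c1)[C@@H]1OC1 | intermediate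
27 | potassium alkoxide of 18 | [K+].[O-][C@H](c1ccc(OCc2ccccc2)c(OCc2ccccc2)c1)[C@@H]1O[C@H]1c1c(OCc2ccccc2)c(Br)c(OCC=C)cc1OCc1ccccc1 | intermediate
28 | 3,5-bis(benzyloxy)benzyne | c1ccccc1COC1=CC(OCc2ccccc2)=CC#C1 | intermediate
29 | (2R,3R)-4β-[4-(allyloxy)-2,6-bis(benzyloxy)-3-bromophenyl]-5,7-bis(benzyloxy)-2-[3,4-bis(benzyloxy)phenyl]chroman-3-ol (2,3-cis, 3,4-trans; protected unit 1) | c9ccccc9COc1cc(OCc9ccccc9)c2c(c1)O[C@H](c8ccc(OCc9ccccc9)c(OCc9ccccc9)c8)[C@H](O)[C@H]2c1c(OCc9ccccc9)c(Br)c(OCC=C)cc1OCc9ccccc9 | intermediate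
30 | 3-O-benzyl ether of 29 | c9ccccc9COc1cc(OCc9ccccc9)c2c(c1)O[C@H](c8ccc(OCc9ccccc9)c(OCc9ccccc9)c8)[C@H](OCc9ccccc9)[C@H]2c1c(OCc9ccccc9)c(Br)c(OCC=C)cc1OCc9ccccc9 | intermediate
31 | phenol from 30 (pendant ring 2,6-bis(benzyloxy)-3-bromo-4-hydroxyphenyl) | c9ccccc9COc1cc(OCc9ccccc9)c2c(c1)O[C@H](c8ccc(OCc9ccccc9)c(OCc9ccccc9)c8)[C@H](OCc9ccccc9)[C@H]2c1c(OCc9ccccc9)c(Br)c(O)cc1OCc9ccccc9 | intermediate
32 | trimethylsilyl ether of 31 | c9ccccc9COc1cc(OCc9ccccc9)c2c(c1)O[C@H](c8ccc(OCc9ccccc9)c(OCc9ccccc9)c8)[C@H](OCc9ccccc9)[C@H]2c1c(OCc9ccccc9)c(Br)c(O[Si](C)(C)C)cc1OCc9ccccc9 | intermediate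
33 | lithium phenoxide from 32 (silicon on the former C–Br carbon) | c9ccccc9COc1cc(OCc9ccccc9)c2c(c1)O[C@H](c8ccc(OCc9ccccc9)c(OCc9ccccc9)c8)[C@H](OCc9ccccc9)[C@H]2c1c(OCc9ccccc9)c([Si](C)(C)C)c([O-])cc1OCc9ccccc9.[Li+] | intermediate
34 | unit 1 silyl triflate (pendant ring 2,6-bis(benzyloxy)-3-(trimethylsilyl)-4-(triflyloxy)phenyl) | c9ccccc9COc1cc(OCc9ccccc9)c2c(c1)O[C@H](c8ccc(OCc9ccccc9)c(OCc9ccccc9)c8)[C@H](OCc9ccccc9)[C@H]2c1c(OCc9ccccc9)c([Si](C)(C)C)c(OS(=O)(=O)C(F)(F)F)cc1OCc9ccccc9 | intermediate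
35 | potassium alkoxide of 21 | [K+].[O-][C@H](c1ccc(OCc2ccccc2)c(OCc2ccccc2)c1)[C@@H]1O[C@H]1c1c(OCC=C)c(Br)c(OCc2ccccc2)cc1OCc1ccccc1 | intermediate
36 | aryne from 34 (triple bond between C3 and C4 of the pendant ring) | c9ccccc9COc1cc(OCc9ccccc9)c2c(c1)O[C@H](c8ccc(OCc9ccccc9)c(OCc9ccccc9)c8)[C@H](OCc9ccccc9)[C@H]2C1=C(OCc9ccccc9)C#CC=C1OCc9ccccc9 | intermediate
37 | dimer 3-ol (unit 1 perbenzylated, 4β→6, unit 2 with free 3-OH and 4β-[2-(allyloxy)-4,6-bis(benzyloxy)-3-bromophenyl]) | c9ccccc9COc1cc(OCc9ccccc9)c2c(c1)O[C@H](c8ccc(OCc9ccccc9)c(OCc9ccccc9)c8)[C@H](OCc9ccccc9)[C@H]2c1c(OCc9ccccc9)cc2c(c1OCc9ccccc9)[C@H](c3c(OCC=C)c(Br)c(OCc9ccccc9)cc3OCc9ccccc9)[C@@H](O)[C@@H](c8ccc(OCc9ccccc9)c(OCc9ccccc9)c8)O2 | intermediate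
38 | 3-O-benzyl ether of 37 | c9ccccc9COc1cc(OCc9ccccc9)c2c(c1)O[C@H](c8ccc(OCc9ccccc9)c(OCc9ccccc9)c8)[C@H](OCc9ccccc9)[C@H]2c1c(OCc9ccccc9)cc2c(c1OCc9ccccc9)[C@H](c3c(OCC=C)c(Br)c(OCc9ccccc9)cc3OCc9ccccc9)[C@@H](OCc9ccccc9)[C@@H](c8ccc(OCc9ccccc9)c(OCc9ccccc9)c8)O2 | intermediate
39 | phenol from 38 (pendant ring 4,6-bis(benzyloxy)-3-bromo-2-hydroxyphenyl) | c9ccccc9COc1cc(OCc9ccccc9)c2c(c1)O[C@H](c8ccc(OCc9ccccc9)c(OCc9ccccc9)c8)[C@H](OCc9ccccc9)[C@H]2c1c(OCc9ccccc9)cc2c(c1OCc9ccccc9)[C@H](c3c(O)c(Br)c(OCc9ccccc9)cc3OCc9ccccc9)[C@@H](OCc9ccccc9)[C@@H](c8ccc(OCc9ccccc9)c(OCc9ccccc9)c8)O2 | intermediate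
40 | trimethylsilyl ether of 39 | c9ccccc9COc1cc(OCc9ccccc9)c2c(c1)O[C@H](c8ccc(OCc9ccccc9)c(OCc9ccccc9)c8)[C@H](OCc9ccccc9)[C@H]2c1c(OCc9ccccc9)cc2c(c1OCc9ccccc9)[C@H](c3c(O[Si](C)(C)C)c(Br)c(OCc9ccccc9)cc3OCc9ccccc9)[C@@H](OCc9ccccc9)[C@@H](c8ccc(OCc9ccccc9)c(OCc9ccccc9)c8)O2 | intermediate
41 | lithium phenoxide from 40 (silicon on the former C–Br carbon) | c9ccccc9COc1cc(OCc9ccccc9)c2c(c1)O[C@H](c8ccc(OCc9ccccc9)c(OCc9ccccc9)c8)[C@H](OCc9ccccc9)[C@H]2c1c(OCc9ccccc9)cc2c(c1OCc9ccccc9)[C@H](c3c([O-])c([Si](C)(C)C)c(OCc9ccccc9)cc3OCc9ccccc9)[C@@H](OCc9ccccc9)[C@@H](c8ccc(OCc9ccccc9)c(OCc9ccccc9)c8)O2.[Li+] | intermediate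
42 | dimer silyl triflate (pendant ring 4,6-bis(benzyloxy)-3-(trimethylsilyl)-2-(triflyloxy)phenyl) | c9ccccc9COc1cc(OCc9ccccc9)c2c(c1)O[C@H](c8ccc(OCc9ccccc9)c(OCc9ccccc9)c8)[C@H](OCc9ccccc9)[C@H]2c1c(OCc9ccccc9)cc2c(c1OCc9ccccc9)[C@H](c3c(OS(=O)(=O)C(F)(F)F)c([Si](C)(C)C)c(OCc9ccccc9)cc3OCc9ccccc9)[C@@H](OCc9ccccc9)[C@@H](c8ccc(OCc9ccccc9)c(OCc9ccccc9)c8)O2 | intermediate
43 | sodium alkoxide of 18 | [Na+].[O-][C@H](c1ccc(OCc2ccccc2)c(OCc2ccccc2)c1)[C@@H]1O[C@H]1c1c(OCc2ccccc2)c(Br)c(OCC=C)cc1OCc1ccccc1 | intermediate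
44 | aryne from 42 (triple bond between C2 and C3 of the pendant ring) | c9ccccc9COc1cc(OCc9ccccc9)c2c(c1)O[C@H](c8ccc(OCc9ccccc9)c(OCc9ccccc9)c8)[C@H](OCc9ccccc9)[C@H]2c1c(OCc9ccccc9)cc2c(c1OCc9ccccc9)[C@H](C3=C(OCc9ccccc9)C=C(OCc9ccccc9)C#C3)[C@@H](OCc9ccccc9)[C@@H](c8ccc(OCc9ccccc9)c(OCc9ccccc9)c8)O2 | intermediate
45 | trimer 3-ol (units 1 and 2 perbenzylated, unit 3 linked 4β→8 with free 3-OH and 4β-[4-(allyloxy)-2,6-bis(benzyloxy)-3-bromophenyl]) | c9ccccc9COc1cc(OCc9ccccc9)c2c(c1)O[C@H](c8ccc(OCc9ccccc9)c(OCc9ccccc9)c8)[C@H](OCc9ccccc9)[C@H]2c1c(OCc9ccccc9)cc2c(c1OCc9ccccc9)[C@H](c1c(OCc9ccccc9)cc(OCc9ccccc9)c3c1O[C@H](c8ccc(OCc9ccccc9)c(OCc9ccccc9)c8)[C@H](O)[C@H]3c1c(OCc9ccccc9)c(Br)c(OCC=C)cc1OCc9ccccc9)[C@@H](OCc9ccccc9)[C@@H](c8ccc(OCc9ccccc9)c(OCc9ccccc9)c8)O2 | intermediate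
46 | 3-O-benzyl ether of 45 | c9ccccc9COc1cc(OCc9ccccc9)c2c(c1)O[C@H](c8ccc(OCc9ccccc9)c(OCc9ccccc9)c8)[C@H](OCc9ccccc9)[C@H]2c1c(OCc9ccccc9)cc2c(c1OCc9ccccc9)[C@H](c1c(OCc9ccccc9)cc(OCc9ccccc9)c3c1O[C@H](c8ccc(OCc9ccccc9)c(OCc9ccccc9)c8)[C@H](OCc9ccccc9)[C@H]3c1c(OCc9ccccc9)c(Br)c(OCC=C)cc1OCc9ccccc9)[C@@H](OCc9ccccc9)[C@@H](c8ccc(OCc9ccccc9)c(OCc9ccccc9)c8)O2 | intermediate
47 | phenol from 46 (pendant ring 2,6-bis(benzyloxy)-3-bromo-4-hydroxyphenyl) | c9ccccc9COc1cc(OCc9ccccc9)c2c(c1)O[C@H](c8ccc(OCc9ccccc9)c(OCc9ccccc9)c8)[C@H](OCc9ccccc9)[C@H]2c1c(OCc9ccccc9)cc2c(c1OCc9ccccc9)[C@H](c1c(OCc9ccccc9)cc(OCc9ccccc9)c3c1O[C@H](c8ccc(OCc9ccccc9)c(OCc9ccccc9)c8)[C@H](OCc9ccccc9)[C@H]3c1c(OCc9ccccc9)c(Br)c(O)cc1OCc9ccccc9)[C@@H](OCc9ccccc9)[C@@H](c8ccc(OCc9ccccc9)c(OCc9ccccc9)c8)O2 | intermediate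
48 | trimethylsilyl ether of 47 | c9ccccc9COc1cc(OCc9ccccc9)c2c(c1)O[C@H](c8ccc(OCc9ccccc9)c(OCc9ccccc9)c8)[C@H](OCc9ccccc9)[C@H]2c1c(OCc9ccccc9)cc2c(c1OCc9ccccc9)[C@H](c1c(OCc9ccccc9)cc(OCc9ccccc9)c3c1O[C@H](c8ccc(OCc9ccccc9)c(OCc9ccccc9)c8)[C@H](OCc9ccccc9)[C@H]3c1c(OCc9ccccc9)c(Br)c(O[Si](C)(C)C)cc1OCc9ccccc9)[C@@H](OCc9ccccc9)[C@@H](c8ccc(OCc9ccccc9)c(OCc9ccccc9)c8)O2 | intermediate
49 | lithium phenoxide from 48 (silicon on the former C–Br carbon) | c9ccccc9COc1cc(OCc9ccccc9)c2c(c1)O[C@H](c8ccc(OCc9ccccc9)c(OCc9ccccc9)c8)[C@H](OCc9ccccc9)[C@H]2c1c(OCc9ccccc9)cc2c(c1OCc9ccccc9)[C@H](c1c(OCc9ccccc9)cc(OCc9ccccc9)c3c1O[C@H](c8ccc(OCc9ccccc9)c(OCc9ccccc9)c8)[C@H](OCc9ccccc9)[C@H]3c1c(OCc9ccccc9)c([Si](C)(C)C)c([O-])cc1OCc9ccccc9)[C@@H](OCc9ccccc9)[C@@H](c8ccc(OCc9ccccc9)c(OCc9ccccc9)c8)O2.[Li+] | intermediate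
50 | trimer silyl triflate (pendant ring 2,6-bis(benzyloxy)-3-(trimethylsilyl)-4-(triflyloxy)phenyl) | c9ccccc9COc1cc(OCc9ccccc9)c2c(c1)O[C@H](c8ccc(OCc9ccccc9)c(OCc9ccccc9)c8)[C@H](OCc9ccccc9)[C@H]2c1c(OCc9ccccc9)cc2c(c1OCc9ccccc9)[C@H](c1c(OCc9ccccc9)cc(OCc9ccccc9)c3c1O[C@H](c8ccc(OCc9ccccc9)c(OCc9ccccc9)c8)[C@H](OCc9ccccc9)[C@H]3c1c(OCc9ccccc9)c([Si](C)(C)C)c(OS(=O)(=O)C(F)(F)F)cc1OCc9ccccc9)[C@@H](OCc9ccccc9)[C@@H](c8ccc(OCc9ccccc9)c(OCc9ccccc9)c8)O2 | intermediate
51 | potassium alkoxide of 26 | [K+].[O-][C@H](c1ccc(OCc2ccccc2)c(OCc2ccccc2)c1)[C@@H]1OC1 | intermediate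
52 | aryne from 50 (triple bond between C3 and C4 of the pendant ring) | c9ccccc9COc1cc(OCc9ccccc9)c2c(c1)O[C@H](c8ccc(OCc9ccccc9)c(OCc9ccccc9)c8)[C@H](OCc9ccccc9)[C@H]2c1c(OCc9ccccc9)cc2c(c1OCc9ccccc9)[C@H](c1c(OCc9ccccc9)cc(OCc9ccccc9)c3c1O[C@H](c8ccc(OCc9ccccc9)c(OCc9ccccc9)c8)[C@H](OCc9ccccc9)[C@H]3C1=C(OCc9ccccc9)C#CC=C1OCc9ccccc9)[C@@H](OCc9ccccc9)[C@@H](c8ccc(OCc9ccccc9)c(OCc9ccccc9)c8)O2 | intermediate
53 | protected tetramer (nineteen benzyl ethers, free 3-OH on unit 4) | c9ccccc9COc1cc(OCc9ccccc9)c2c(c1)O[C@H](c8ccc(OCc9ccccc9)c(OCc9ccccc9)c8)[C@H](OCc9ccccc9)[C@H]2c1c(OCc9ccccc9)cc2c(c1OCc9ccccc9)[C@H](c1c(OCc9ccccc9)cc(OCc9ccccc9)c3c1O[C@H](c8ccc(OCc9ccccc9)c(OCc9ccccc9)c8)[C@H](OCc9ccccc9)[C@H]3c1c(OCc9ccccc9)cc3c(c1OCc9ccccc9)C[C@@H](O)[C@@H](c8ccc(OCc9ccccc9)c(OCc9ccccc9)c8)O3)[C@@H](OCc9ccccc9)[C@@H](c8ccc(OCc9ccccc9)c(OCc9ccccc9)c8)O2 | intermediate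
54 | CNP0120618.1, epicatechin-(4β→6)-epicatechin-(4β→8)-epicatechin-(4β→6)-epicatechin | Oc1cc(O)c2c(c1)O[C@H](c1ccc(O)c(O)c1)[C@H](O)[C@H]2c1c(O)cc2c(c1O)[C@H](c1c(O)cc(O)c3c1O[C@H](c1ccc(O)c(O)c1)[C@H](O)[C@H]3c1c(O)cc3c(c1O)C[C@@H](O)[C@@H](c1ccc(O)c(O)c1)O3)[C@@H](O)[C@@H](c1ccc(O)c(O)c1)O2 | target

## Step count and risks

Total step count: 34 steps.
Longest linear sequence: 20 steps (steps 5, 6, 7, 11, 12, 13, then 21 to 34).

The three steps most likely to fail are three of the four annulations.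

**Step 21 (first annulation, on which every later step depends).** The aryl anion formed after O-addition may be lost before it closes the ring. Possible processes are proton transfer to the anion from C2–H or from a benzylic CH2, and ionisation or Payne migration of the electron-rich oxirane alkoxide before it meets the aryne.

Fallback: it sets out from epoxy ketone 17 and bromophenol 5 and comes back at 29. Chelation-controlled reduction of 17 with Zn(BH4)2 (Et2O, −20 °C) should give the erythro epoxy alcohol F1, the diastereomer that simple hydrides favour. Mitsunobu etherification of this alcohol with 5 (PPh3, DIAD, toluene, 0 °C) inverts the carbinol carbon and should give the aryl ether F2, which already holds O1–C8a and the C2 configuration of 29. Bromine–lithium exchange at both aryl bromides (t-BuLi, THF, −100 °C) then lets the aryllithium ortho to the ether oxygen open the oxirane at C4 in the 6-endo mode (Parham cyclisation). The aryllithium left on the pendant ring is brominated again with BrCl2C–CCl2Br before work-up, which returns 29.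

**Step 29 (unit 3, the most demanding case).** The alkoxide must add to the aryne carbon that lies beside the bulky C4 substituent of unit 2. Slow addition there would let attack at the other aryne carbon or decay of the aryne win.

Fallback: it sets out from phenol 39 and epoxy ketone 17 and comes back at 45. Zn(BH4)2 reduction of 17 gives the erythro epoxy alcohol F3 (the same compound as F1). Mitsunobu etherification of the hindered phenol 39 with this alcohol (PBu3, 1,1'-(azodicarbonyl)dipiperidine, toluene) inverts the carbinol carbon and should give the aryl ether F4. t-BuLi (THF, −100 °C) exchanges both bromines, the aryllithium beside the ether oxygen closes ring C of unit 3 by 6-endo opening of the oxirane, and BrCl2C–CCl2Br restores the bromine on the pendant ring, which returns 45.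

**Step 33 (unit 4).** The terminal oxirane has no benzylic activation, so 5-exo attack at the secondary carbon or Payne migration of alkoxide 51 to the internal epoxide may compete with the 6-endo closure.

Fallback: it sets out from phenol 47 and the erythro epoxy alcohol 24 and comes back at 53. Mitsunobu etherification of 47 with 24 (PPh3, DIAD, toluene, 0 °C) inverts the carbinol carbon and should give the aryl glycidyl-type ether F5. Bromine–lithium exchange of its single aryl bromide (t-BuLi, THF, −100 °C) is followed by Parham-type cyclisation at the terminal CH2, with MgBr2·OEt2 added to favour the six-membered ring over the five-membered one, which returns 53.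

## Further compounds

F1 | step 21 | (S)-[3,4-bis(benzyloxy)phenyl]{(2S,3S)-3-[4-(allyloxy)-2,6-bis(benzyloxy)-3-bromophenyl]oxiran-2-yl}methanol (erythro) | O[C@@H](c1ccc(OCc2ccccc2)c(OCc2ccccc2)c1)[C@@H]1O[C@H]1c1c(OCc2ccccc2)c(Br)c(OCC=C)cc1OCc1ccccc1
F2 | step 21 | 2-bromo-3,5-bis(benzyloxy)phenyl ether of 18 at the carbinol oxygen (R at the ether carbon, oxirane 2R,3S) | Brc1c(OCc2ccccc2)cc(OCc2ccccc2)cc1O[C@H](c1ccc(OCc2ccccc2)c(OCc2ccccc2)c1)[C@@H]1O[C@H]1c1c(OCc2ccccc2)c(Br)c(OCC=C)cc1OCc1ccccc1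
F3 | step 29 | (S)-[3,4-bis(benzyloxy)phenyl]{(2S,3S)-3-[4-(allyloxy)-2,6-bis(benzyloxy)-3-bromophenyl]oxiran-2-yl}methanol (erythro, identical with F1) | O[C@@H](c1ccc(OCc2ccccc2)c(OCc2ccccc2)c1)[C@@H]1O[C@H]1c1c(OCc2ccccc2)c(Br)c(OCC=C)cc1OCc1ccccc1
F4 | step 29 | aryl ether of phenol 39 with the carbinol carbon of the epoxy alcohol (R at the ether carbon, oxirane 2R,3S) | c9ccccc9COc1cc(OCc9ccccc9)c2c(c1)O[C@H](c8ccc(OCc9ccccc9)c(OCc9ccccc9)c8)[C@H](OCc9ccccc9)[C@H]2c1c(OCc9ccccc9)cc2c(c1OCc9ccccc9)[C@H](c3c(O[C@H](c8ccc(OCc9ccccc9)c(OCc9ccccc9)c8)[C@@H]4O[C@H]4c5c(OCc9ccccc9)c(Br)c(OCC=C)cc5OCc9ccccc9)c(Br)c(OCc9ccccc9)cc3OCc9ccccc9)[C@@H](OCc9ccccc9)[C@@H](c8ccc(OCc9ccccc9)c(OCc9ccccc9)c8)O2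
F5 | step 33 | aryl ether of phenol 47 with the carbinol carbon of the terminal epoxy alcohol (R at the ether carbon, oxirane 2R) | c9ccccc9COc1cc(OCc9ccccc9)c2c(c1)O[C@H](c8ccc(OCc9ccccc9)c(OCc9ccccc9)c8)[C@H](OCc9ccccc9)[C@H]2c1c(OCc9ccccc9)cc2c(c1OCc9ccccc9)[C@H](c1c(OCc9ccccc9)cc(OCc9ccccc9)c3c1O[C@H](c8ccc(OCc9ccccc9)c(OCc9ccccc9)c8)[C@H](OCc9ccccc9)[C@H]3c1c(OCc9ccccc9)c(Br)c(O[C@H](c8ccc(OCc9ccccc9)c(OCc9ccccc9)c8)[C@@H]4OC4)cc1OCc9ccccc9)[C@@H](OCc9ccccc9)[C@@H](c8ccc(OCc9ccccc9)c(OCc9ccccc9)c8)O2
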